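**Retrosynthetic overview**
1. Ester C–O bond: target ⇒ linoleoyl chloride + the (S)-1,3-diol, acylated only at the primary OH (tertiary OH and indole N–H stay free).
2. Aryl–prenyl bond: Stille coupling on the 6-bromo diol, placed after all Lewis-acid and Grignard chemistry so the prenyl alkene never meets TiCl4/formaldehyde.
3. Tertiary carbinol: two MeMgBr additions to a methyl 3-hydroxy-2-(indol-3-yl)propanoate.
4. Stereocentre: Evans titanium-enolate hydroxymethylation of the N-(6-bromoindol-3-ylacetyl) (4R)-4-benzyloxazolidin-2-one, with the indole nitrogen Boc-protected.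
5. Ring formation: none. The indole is bought intact as 6-bromoindole-3-acetic acid, and the oxazolidinone is a bought, recovered auxiliary.

Assumption: 2-(6-bromo-1H-indol-3-yl)acetic acid, (4R)-4-benzyl-1,3-oxazolidin-2-one, tributyl(3-methylbut-2-en-1-yl)stannane and linoleoyl chloride are taken as commercially available; the stereocentre of the target is read as (S).

**Route**

Step 1
Reactants: 1 2-(6-bromo-1H-indol-3-yl)acetic acid; 2 (4R)-4-benzyl-1,3-oxazolidin-2-one
Product: 4 (4R)-4-benzyl-3-[2-(6-bromo-1H-indol-3-yl)acetyl]-1,3-oxazolidin-2-one, via mixed pivalic anhydride 3 (not isolated)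
Conditions: PivCl (1.1 equiv), Et3N (2.5 equiv), THF, −20 °C, 1 h; then LiCl (1.1 equiv), 2 (1.05 equiv), −20 °C → rt
Reagents that add atoms: none
Why: N-acylation of the oxazolidinone through a mixed anhydride (LiCl/Et3N soft-deprotonation protocol) attaches the Evans auxiliary, and the indole N–H is not acylated in the absence of a strong base or DMAP.

Step 2
Reactants: 4 (4R)-4-benzyl-3-[2-(6-bromo-1H-indol-3-yl)acetyl]-1,3-oxazolidin-2-one
Product: 5 tert-butyl 3-{2-[(4R)-4-benzyl-2-oxo-1,3-oxazolidin-3-yl]-2-oxoethyl}-6-bromo-1H-indole-1-carboxylate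
Conditions: Boc2O (1.2 equiv), DMAP (10 mol%), MeCN, rt
Reagents that add atoms: di-tert-butyl dicarbonate, CC(C)(C)OC(=O)OC(=O)OC(C)(C)C
Why: DMAP-catalysed Boc protection of the indole nitrogen runs under neutral conditions that do not enolise the imide, and the carbamate switches off indole N1/C2 nucleophilicity for the Lewis-acidic step that follows.

Step 3
Reactants: 5 tert-butyl 3-{2-[(4R)-4-benzyl-2-oxo-1,3-oxazolidin-3-yl]-2-oxoethyl}-6-bromo-1H-indole-1-carboxylate
Product: 7 tert-butyl 3-{(2S)-1-[(4R)-4-benzyl-2-oxo-1,3-oxazolidin-3-yl]-3-hydroxy-1-oxopropan-2-yl}-6-bromo-1H-indole-1-carboxylate, via trichlorotitanium Z-enolate 6 (not isolated)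
Conditions: TiCl4 (1.1 equiv), i-Pr2NEt (1.15 equiv), CH2Cl2, 0 °C, 1 h; then 1,3,5-trioxane (1.2 equiv), TiCl4 (1.1 equiv), 0 °C, 2 h; aq NH4Cl
Reagents that add atoms: 1,3,5-trioxane (formaldehyde trimer), C1OCOCO1
Why: In this Evans asymmetric hydroxymethylation (aldol-type alkylation of a chelated chlorotitanium Z-enolate with TiCl4-activated formaldehyde) the electrophile adds to the enolate face opposite the benzyl group of the (4R)-auxiliary, which sets the new stereocentre as (2S) with an expected dr of at least 95:5, and allylic strain in the imide product protects this α-aryl centre from epimerisation.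

Step 4
Reactants: 7 tert-butyl 3-{(2S)-1-[(4R)-4-benzyl-2-oxo-1,3-oxazolidin-3-yl]-3-hydroxy-1-oxopropan-2-yl}-6-bromo-1H-indole-1-carboxylate
Product: 8 tert-butyl 6-bromo-3-[(2S)-3-hydroxy-1-methoxy-1-oxopropan-2-yl]-1H-indole-1-carboxylate
Conditions: MeOMgBr (3 equiv, made in the flask from MeMgBr and MeOH), MeOH/CH2Cl2, 0 °C, 20 min; pH 7 buffer
Reagents that add atoms: methanol (delivered as bromomagnesium methoxide), CO
Why: Transesterification of the imide with bromomagnesium methoxide (Evans auxiliary removal) is assisted by the neighbouring hydroxyl and is complete within minutes at 0 °C under weakly basic conditions, so the α-aryl stereocentre is kept, no new stereocentre is formed and the auxiliary is returned.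

Step 5
Reactants: 8 tert-butyl 6-bromo-3-[(2S)-3-hydroxy-1-methoxy-1-oxopropan-2-yl]-1H-indole-1-carboxylate
Product: 11 (2S)-2-(6-bromo-1H-indol-3-yl)-3-methylbutane-1,3-diol, via methyl ketone 9 (not isolated), via N-Boc diol 10 (not isolated)
Conditions: MeMgBr (4.5 equiv), THF, −40 → 0 °C; aq NH4Cl work-up; then crude 10, K2CO3, MeOH, 50 °C
Reagents that add atoms: methylmagnesium bromide, C[Mg]Br
Why: Double Grignard addition to the ester gives the tertiary carbinol, the magnesium alkoxide formed first from the β-hydroxyl chelating the carbonyl so that addition outruns enolisation and the existing stereocentre (afterwards no longer α to a carbonyl) is retained, and carbonate-mediated methanolysis then cleaves the indole N-Boc carbamate.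

Step 6
Reactants: 11 (2S)-2-(6-bromo-1H-indol-3-yl)-3-methylbutane-1,3-diol
Product: 12 (2S)-3-methyl-2-[6-(3-methylbut-2-en-1-yl)-1H-indol-3-yl]butane-1,3-diol
Conditions: tributyl(3-methylbut-2-en-1-yl)stannane (1.5 equiv), Pd(PPh3)4 (5 mol%), DMF, 100 °C
Reagents that add atoms: tributyl(3-methylbut-2-en-1-yl)stannane, CCCC[Sn](CCCC)(CCCC)CC=C(C)C
Why: Stille cross-coupling of the aryl bromide under zerovalent palladium catalysis tolerates the free N–H and hydroxyl groups and gives the linear prenyl group because reductive elimination takes place at the unhindered primary terminus of the allyl ligand, the stereocentre being untouched.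

Step 7
Reactants: 12 (2S)-3-methyl-2-[6-(3-methylbut-2-en-1-yl)-1H-indol-3-yl]butane-1,3-diol; 13 (9Z,12Z)-octadeca-9,12-dienoyl chloride (linoleoyl chloride)
Product: 14 (2S)-3-hydroxy-3-methyl-2-[6-(3-methylbut-2-en-1-yl)-1H-indol-3-yl]butyl (9Z,12Z)-octadeca-9,12-dienoate (CNP0180241.1)
Conditions: 13 (1.05 equiv), 2,4,6-collidine (2 equiv), CH2Cl2, −78 → −20 °C
Reagents that add atoms: none
Why: Chemoselective O-acylation with an acid chloride and a hindered pyridine base at low temperature esterifies only the unhindered primary hydroxyl, since the tertiary hydroxyl and the non-basic indole N–H do not react, and leaves the skipped (Z,Z)-diene, the prenyl group and the stereocentre unchanged.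

**Compound list**
1 | 2-(6-bromo-1H-indol-3-yl)acetic acid | OC(=O)Cc1c[nH]c2cc(Br)ccc12 | starting material
2 | (4R)-4-benzyl-1,3-oxazolidin-2-one | O=C1N[C@H](Cc2ccccc2)CO1 | starting material
3 | 2-(6-bromo-1H-indol-3-yl)acetic 2,2-dimethylpropanoic anhydride (mixed pivalic anhydride) | CC(C)(C)C(=O)OC(=O)Cc1c[nH]c2cc(Br)ccc12 | intermediate
4 | (4R)-4-benzyl-3-[2-(6-bromo-1H-indol-3-yl)acetyl]-1,3-oxazolidin-2-one | O=C(Cc1c[nH]c2cc(Br)ccc12)N1[C@H](Cc2ccccc2)COC1=O | intermediate
5 | tert-butyl 3-{2-[(4R)-4-benzyl-2-oxo-1,3-oxazolidin-3-yl]-2-oxoethyl}-6-bromo-1H-indole-1-carboxylate | O=C(Cc1cn(C(=O)OC(C)(C)C)c2cc(Br)ccc12)N1[C@H](Cc2ccccc2)COC1=O | intermediate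
6 | trichlorotitanium (Z)-enolate of 5 | Cl[Ti](Cl)(Cl)O/C(=C\c1cn(C(=O)OC(C)(C)C)c2cc(Br)ccc12)N1[C@H](Cc2ccccc2)COC1=O | intermediate
7 | tert-butyl 3-{(2S)-1-[(4R)-4-benzyl-2-oxo-1,3-oxazolidin-3-yl]-3-hydroxy-1-oxopropan-2-yl}-6-bromo-1H-indole-1-carboxylate | OC[C@H](c1cn(C(=O)OC(C)(C)C)c2cc(Br)ccc12)C(=O)N1[C@H](Cc2ccccc2)COC1=O | intermediate
8 | tert-butyl 6-bromo-3-[(2S)-3-hydroxy-1-methoxy-1-oxopropan-2-yl]-1H-indole-1-carboxylate | OC[C@H](c1cn(C(=O)OC(C)(C)C)c2cc(Br)ccc12)C(=O)OC | intermediate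
9 | tert-butyl 6-bromo-3-[(2S)-1-hydroxy-3-oxobutan-2-yl]-1H-indole-1-carboxylate (methyl ketone) | OC[C@H](c1cn(C(=O)OC(C)(C)C)c2cc(Br)ccc12)C(C)=O | intermediate
10 | tert-butyl 6-bromo-3-[(2S)-1,3-dihydroxy-3-methylbutan-2-yl]-1H-indole-1-carboxylate (N-Boc diol) | OC[C@H](c1cn(C(=O)OC(C)(C)C)c2cc(Br)ccc12)C(C)(C)O | intermediate
11 | (2S)-2-(6-bromo-1H-indol-3-yl)-3-methylbutane-1,3-diol | OC[C@H](c1c[nH]c2cc(Br)ccc12)C(C)(C)O | intermediate
12 | (2S)-3-methyl-2-[6-(3-methylbut-2-en-1-yl)-1H-indol-3-yl]butane-1,3-diol | OC[C@H](c1c[nH]c2cc(CC=C(C)C)ccc12)C(C)(C)O | intermediate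
13 | (9Z,12Z)-octadeca-9,12-dienoyl chloride (linoleoyl chloride) | CCCCC/C=C\C/C=C\CCCCCCCC(=O)Cl | starting material
14 | (2S)-3-hydroxy-3-methyl-2-[6-(3-methylbut-2-en-1-yl)-1H-indol-3-yl]butyl (9Z,12Z)-octadeca-9,12-dienoate | CCCCC/C=C\C/C=C\CCCCCCCC(=O)OC[C@H](c1c[nH]c2cc(CC=C(C)C)ccc12)C(C)(C)O | target

**Totals**
Total step count: 7. Longest linear sequence: 7 steps (1 → 14).

**Steps most likely to fail, with fallbacks**

Step 3 (titanium-enolate hydroxymethylation). The risks are loss of the N-Boc group under TiCl4, attack of activated formaldehyde on the indole, and incomplete diastereocontrol. The fallback sets out from compound 5 and comes back to the route at compound 7, bringing in the one-carbon unit under basic conditions without a Lewis acid. Compound 5 is deprotonated with NaN(SiMe3)2 in THF at −78 °C to the chelated sodium (Z)-enolate of 5 F1. This is C-alkylated with 4-methoxybenzyl chloromethyl ether, with the same facial sense (anti to the benzyl group), to give (4R)-4-benzyl-3-{(2S)-2-[6-bromo-1-(tert-butoxycarbonyl)indol-3-yl]-3-[(4-methoxybenzyl)oxy]propanoyl}-1,3-oxazolidin-2-one F2. The 4-methoxybenzyl group is then removed oxidatively with DDQ in CH2Cl2/water to give 7.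

Step 5 (double Grignard addition). The risks are enolisation of the α-aryl ester 8 or of the ketone 9 with loss of ee, and retro-aldol loss of formaldehyde. The fallback sets out from compound 1 and comes back to the route at compound 10; it installs the carbinol before the auxiliary is removed, so the stereocentre is never α to a free ester or ketone. Acid 1 is coupled through 3, under the conditions of step 1, with the enantiomeric commercial auxiliary (4S)-4-benzyl-1,3-oxazolidin-2-one to give (4S)-4-benzyl-3-[2-(6-bromo-1H-indol-3-yl)acetyl]-1,3-oxazolidin-2-one F3. N-Boc protection (Boc2O, DMAP) gives tert-butyl 3-{2-[(4S)-4-benzyl-2-oxo-1,3-oxazolidin-3-yl]-2-oxoethyl}-6-bromo-1H-indole-1-carboxylate F4. LiN(SiMe3)2 in THF at −78 °C gives the chelated lithium (Z)-enolate of F4 F5, which adds to acetone in an aldol addition, quenched cold with acetic acid. Attack on the face away from the benzyl group is assumed by analogy with alkylation of such chelated enolates and is not separately established for a ketone electrophile. The product is the tertiary aldol (4S)-4-benzyl-3-{(2R)-2-[6-bromo-1-(tert-butoxycarbonyl)indol-3-yl]-3-hydroxy-3-methylbutanoyl}-1,3-oxazolidin-2-one F6. Reductive removal of the auxiliary with LiBH4 (THF, 1 equiv MeOH, 0 °C) gives 10, which goes through the carbonate/methanol stage of step 5 to 11.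

Step 6 (Stille prenylation). The risks are γ-coupling to the reverse-prenyl isomer, alkene migration, and slow coupling on the unprotected diol. The fallback sets out from compound 11 and comes back to the route at compound 12 by inverting the polarity of the coupling. Miyaura borylation of 11 (bis(pinacolato)diboron, PdCl2(dppf) with dppf = 1,1'-bis(diphenylphosphino)ferrocene, KOAc, dioxane, 90 °C) gives (2S)-3-methyl-2-[6-(4,4,5,5-tetramethyl-1,3,2-dioxaborolan-2-yl)-1H-indol-3-yl]butane-1,3-diol F7. Suzuki–Miyaura allyl–aryl coupling of F7 with 1-bromo-3-methylbut-2-ene (Pd(PPh3)4, K2CO3, THF/water, 60 °C) joins the aryl group to the unsubstituted terminus of the prenylpalladium intermediate and gives 12.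

**Further compounds**
F1 | step 3 | sodium (Z)-enolate of 5 | [Na]O/C(=C\c1cn(C(=O)OC(C)(C)C)c2cc(Br)ccc12)N1[C@H](Cc2ccccc2)COC1=O
F2 | step 3 | (4R)-4-benzyl-3-{(2S)-2-[6-bromo-1-(tert-butoxycarbonyl)indol-3-yl]-3-[(4-methoxybenzyl)oxy]propanoyl}-1,3-oxazolidin-2-one | COc1ccc(COC[C@H](c2cn(C(=O)OC(C)(C)C)c3cc(Br)ccc23)C(=O)N2[C@H](Cc3ccccc3)COC2=O)cc1
F3 | step 5 | (4S)-4-benzyl-3-[2-(6-bromo-1H-indol-3-yl)acetyl]-1,3-oxazolidin-2-one | O=C(Cc1c[nH]c2cc(Br)ccc12)N1[C@@H](Cc2ccccc2)COC1=O
F4 | step 5 | tert-butyl 3-{2-[(4S)-4-benzyl-2-oxo-1,3-oxazolidin-3-yl]-2-oxoethyl}-6-bromo-1H-indole-1-carboxylate | O=C(Cc1cn(C(=O)OC(C)(C)C)c2cc(Br)ccc12)N1[C@@H](Cc2ccccc2)COC1=O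
F5 | step 5 | lithium (Z)-enolate of F4 | [Li]O/C(=C\c1cn(C(=O)OC(C)(C)C)c2cc(Br)ccc12)N1[C@@H](Cc2ccccc2)COC1=O
F6 | step 5 | (4S)-4-benzyl-3-{(2R)-2-[6-bromo-1-(tert-butoxycarbonyl)indol-3-yl]-3-hydroxy-3-methylbutanoyl}-1,3-oxazolidin-2-one | O=C([C@H](c1cn(C(=O)OC(C)(C)C)c2cc(Br)ccc12)C(C)(C)O)N1[C@@H](Cc2ccccc2)COC1=O
F7 | step 6 | (2S)-3-methyl-2-[6-(4,4,5,5-tetramethyl-1,3,2-dioxaborolan-2-yl)-1H-indol-3-yl]butane-1,3-diol | OC[C@H](c1c[nH]c2cc(B3OC(C)(C)C(C)(C)O3)ccc12)C(C)(C)O
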